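**Retrosynthetic overview**

- Rings are lettered A (phloroglucinol end) to F (pyrogallol end). In each ring C4 is the oxygen-bearing carbon between the two C–OH carbons and C1 the oxygen-bearing carbon para to it; every ether oxygen joins C4 of one ring to C1 of the next.
- Feature used: ring C is a 2,5-bis(aryloxy)resorcinol, the aromatised form of a six-carbon 3,5-dicarbonyl chain. Its C1 oxygen (to ring B) can be an aryl enol ether, its C4 oxygen (to ring D) can sit on an aryloxyacetyl carbon, and C3–OH and C5–OH come from two ester carbonyls.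
- Last step: BBr3 removes twelve methyl ethers from 17. Before it, ring C (the only ring made, formed last) is closed from crotonate 7 (C1, C2, C5, C6) and aryloxyacetate 14 (C3, C4): bond C2–C3 by γ-acylation of the dienolate, then bond C4–C5 by Claisen condensation.
- 7 comes from oxa-Michael addition of fragment AB phenol 5 to methyl but-2-ynoate; 5 from Ullmann coupling of 2,4,6-trimethoxyphenol with benzyl-protected 4-bromo-2,6-dimethoxyphenol.
- 14 comes from O-alkylation of fragment DEF phenol 12; 12 from two iodide-selective Ullmann couplings of 4-bromo-2,6-dimethoxyphenol (ring E, then ring D) onto 5-iodo-1,2,3-trimethoxybenzene (ring F), with a bromide-to-iodide exchange between them and hydroxylation of the last bromide.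

Key step: step 10

Remark: the target has no stereocentre. 2,4,6-Trimethoxyphenol (3) and 5-iodo-1,2,3-trimethoxybenzene (8) are taken as catalogue compounds. All electron-rich phenols are handled under argon.

**Route**

Step 1
Reactants: 1 4-bromo-2,6-dimethoxyphenol
Product: 2 2-(benzyloxy)-5-bromo-1,3-dimethoxybenzene
Conditions: BnBr, K2CO3, DMF, rt
Reagents that add atoms: benzyl bromide, BrCc1ccccc1
Why: Williamson O-benzylation of the phenoxide by a primary benzylic bromide masks the C4 oxygen of ring B, so that this ring can act only as the aryl halide partner in step 2.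

Step 2
Reactants: 2 2-(benzyloxy)-5-bromo-1,3-dimethoxybenzene; 3 2,4,6-trimethoxyphenol
Product: 4 2-(benzyloxy)-1,3-dimethoxy-5-(2,4,6-trimethoxyphenoxy)benzene
Conditions: CuI (10 mol%), picolinic acid (20 mol%), K3PO4, DMSO, 90 °C, argon
Reagents that add atoms: none
Why: Ullmann-type C–O coupling with CuI and picolinic acid, a system that accepts di-ortho-substituted electron-rich phenoxides, and the bromine of 2 sits between two ring hydrogens.

Step 3
Reactants: 4 2-(benzyloxy)-1,3-dimethoxy-5-(2,4,6-trimethoxyphenoxy)benzene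
Product: 5 2,6-dimethoxy-4-(2,4,6-trimethoxyphenoxy)phenol (fragment AB phenol)
Conditions: H2 (1 atm), Pd/C, EtOAc–MeOH, rt
Reagents that add atoms: none
Why: Hydrogenolysis cleaves only the benzylic C–O bond; the methyl ethers and the diaryl ether have no benzylic C–O bond and should remain.

Step 4
Reactants: 5 2,6-dimethoxy-4-(2,4,6-trimethoxyphenoxy)phenol; 6 methyl but-2-ynoate
Product: 7 methyl (E)-3-[2,6-dimethoxy-4-(2,4,6-trimethoxyphenoxy)phenoxy]but-2-enoate
Conditions: DABCO (0.5 equiv), MeCN, 60 °C
Reagents that add atoms: none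
Why: Amine-catalysed oxa-Michael addition of the phenol to the β-carbon of the ynoate should give the thermodynamically preferred E enol ether (methyl cis to the ester), and any Z isomer would converge on the same dienolate in step 10.

Step 5
Reactants: 1 4-bromo-2,6-dimethoxyphenol; 8 5-iodo-1,2,3-trimethoxybenzene
Product: 9 5-bromo-1,3-dimethoxy-2-(3,4,5-trimethoxyphenoxy)benzene (fragment EF bromide)
Conditions: CuI (10 mol%), picolinic acid (20 mol%), K3PO4, DMSO, 80 °C, argon
Reagents that add atoms: none
Why: Ullmann C–O coupling that discriminates between the halogens: the aryl iodide reacts at 80 °C while the C–Br bond of 1, para to the phenoxide oxygen, is far slower, so ring E should arrive with its bromine intact.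

Step 6
Reactants: 9 5-bromo-1,3-dimethoxy-2-(3,4,5-trimethoxyphenoxy)benzene
Product: 10 5-iodo-1,3-dimethoxy-2-(3,4,5-trimethoxyphenoxy)benzene
Conditions: CuI (5 mol%), NaI (2 equiv), trans-N,N'-dimethylcyclohexane-1,2-diamine (10 mol%), 1,4-dioxane, 110 °C
Reagents that add atoms: sodium iodide, [Na+].[I-]
Why: Aromatic Finkelstein reaction catalysed by CuI and a diamine, driven by precipitation of NaBr from dioxane, turns the bromide into an iodide so that the next coupling can again tell iodide from bromide.

Step 7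
Reactants: 10 5-iodo-1,3-dimethoxy-2-(3,4,5-trimethoxyphenoxy)benzene; 1 4-bromo-2,6-dimethoxyphenol
Product: 11 5-bromo-2-[3,5-dimethoxy-4-(3,4,5-trimethoxyphenoxy)phenoxy]-1,3-dimethoxybenzene (fragment DEF bromide)
Conditions: CuI (10 mol%), picolinic acid (20 mol%), K3PO4, DMSO, 80 °C, argon
Reagents that add atoms: none
Why: The same iodide-selective Ullmann coupling joins the hindered C4 oxygen of ring D to the unhindered C1 of ring E and leaves a bromine at C1 of ring D.

Step 8
Reactants: 11 5-bromo-2-[3,5-dimethoxy-4-(3,4,5-trimethoxyphenoxy)phenoxy]-1,3-dimethoxybenzene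
Product: 12 4-[3,5-dimethoxy-4-(3,4,5-trimethoxyphenoxy)phenoxy]-3,5-dimethoxyphenol (fragment DEF phenol)
Conditions: Pd2(dba)3 (2 mol%), tBuXPhos (8 mol%), KOH, 1,4-dioxane–H2O, 100 °C; then aq. HCl
Reagents that add atoms: potassium hydroxide, [K+].[OH-]
Why: Palladium-catalysed C–O cross-coupling of an unhindered aryl bromide with hydroxide using a bulky biaryl phosphine, to which diaryl and methyl ethers are inert.

Step 9
Reactants: 12 4-[3,5-dimethoxy-4-(3,4,5-trimethoxyphenoxy)phenoxy]-3,5-dimethoxyphenol; 13 methyl bromoacetate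
Product: 14 methyl 2-{4-[3,5-dimethoxy-4-(3,4,5-trimethoxyphenoxy)phenoxy]-3,5-dimethoxyphenoxy}acetate
Conditions: K2CO3, acetone, reflux
Reagents that add atoms: none
Why: Williamson alkylation (SN2) of an unhindered phenoxide by an α-bromo ester.

Step 10
Reactants: 7 methyl (E)-3-[2,6-dimethoxy-4-(2,4,6-trimethoxyphenoxy)phenoxy]but-2-enoate; 14 methyl 2-{4-[3,5-dimethoxy-4-(3,4,5-trimethoxyphenoxy)phenoxy]-3,5-dimethoxyphenoxy}acetate
Product: 17 2-{4-[3,5-dimethoxy-4-(3,4,5-trimethoxyphenoxy)phenoxy]-3,5-dimethoxyphenoxy}-5-[2,6-dimethoxy-4-(2,4,6-trimethoxyphenoxy)phenoxy]benzene-1,3-diol, via lithium dienolate 15 (not isolated), via acyclic keto ester 16 (not isolated)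
Conditions: 7 (2.1 equiv), LiN(iPr)2 (2.2 equiv), THF, −78 °C; 14 (1 equiv), −78→−20 °C; then tBuOH, KOtBu (3 equiv), 50 °C; aq. HCl, argon
Reagents that add atoms: none
Why: Proposed new method: LiN(iPr)2 removes a proton from the methyl group of 7 (cis to the ester in the E isomer) and dienolate 15 attacks the ester carbonyl of 14 through its terminal carbon, an enol-ether carbon made nucleophilic by the aryloxy group; loss of methoxide forms bond C2–C3 of ring C and gives 16, which the second equivalent of 15 holds as the enolate of its doubly activated CH2 (C2 of ring C). In that anion the crotonate ester is part of a vinylogous enolate and cannot be attacked, so tBuOH and KOtBu are added to let protons shuttle: the minor tautomer with C2 protonated and the aryloxymethyl ketone enolised closes through its carbon (C4 of ring C) onto the ester carbonyl (C5), a 6-(enolendo)-exo-trig Claisen condensation, and loss of methoxide with tautomerisation should give the resorcinol bis-phenoxide. The closest known reactions are the γ-additions of lithium dienolates of 3-alkoxycrotonates to carbonyl compounds, the γ-acylation of acetoacetate dianions by esters, the Claisen cyclisation of 3,5-dioxohexanoates to phloroglucinols and the base-mediated conversion of 4-alkoxy-6-methyl-2-pyranones into 5-alkoxyresorcinols; new is the pairing of two aryloxy-bearing partners, so that both crowded diaryl ether oxygens are in place before the ring exists. No stereocentre is formed. The step needs γ- over α-acylation, which the 3-aryloxy group should secure; acylation faster than proton transfer from 14, favoured by low temperature and the activated α-aryloxy ester; and carbon over oxygen closure, expected because the 2-pyranone from oxygen attack is reopened by alkoxide whereas the carbocycle leaves the equilibrium as an aromatic phenoxide.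

Step 11
Reactants: 17 the hexamer dodecamethyl ether with free hydroxyls at C3 and C5 of ring C
Product: 18 CNP0187343.0 (the fully free hexamer, fourteen hydroxyls)
Conditions: BBr3 (30 equiv), CH2Cl2, −78 °C→rt, argon; ice–water quench; reverse-phase chromatography in degassed solvent
Reagents that add atoms: none
Why: BBr3 cleaves aryl methyl ethers by coordination to oxygen and SN2 attack of bromide at the methyl carbon, whereas the diaryl ether oxygens carry no sp3 carbon and should survive, and the aryl borates hydrolyse on work-up.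

**Compound list**

1 | 4-bromo-2,6-dimethoxyphenol | COc1cc(Br)cc(OC)c1O | starting material
2 | 2-(benzyloxy)-5-bromo-1,3-dimethoxybenzene | COc1cc(Br)cc(OC)c1OCc1ccccc1 | intermediate
3 | 2,4,6-trimethoxyphenol | COc1cc(OC)c(O)c(OC)c1 | starting material
4 | 2-(benzyloxy)-1,3-dimethoxy-5-(2,4,6-trimethoxyphenoxy)benzene | COc1cc(OC)c(Oc2cc(OC)c(OCc3ccccc3)c(OC)c2)c(OC)c1 | intermediate
5 | 2,6-dimethoxy-4-(2,4,6-trimethoxyphenoxy)phenol (fragment AB phenol) | COc1cc(OC)c(Oc2cc(OC)c(O)c(OC)c2)c(OC)c1 | intermediate
6 | methyl but-2-ynoate | CC#CC(=O)OC | starting material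
7 | methyl (E)-3-[2,6-dimethoxy-4-(2,4,6-trimethoxyphenoxy)phenoxy]but-2-enoate | COC(=O)/C=C(/Oc1c(OC)cc(Oc2c(OC)cc(OC)cc2OC)cc1OC)C | intermediate
8 | 5-iodo-1,2,3-trimethoxybenzene | COc1cc(I)cc(OC)c1OC | starting material
9 | 5-bromo-1,3-dimethoxy-2-(3,4,5-trimethoxyphenoxy)benzene (fragment EF bromide) | COc1cc(Oc2c(OC)cc(Br)cc2OC)cc(OC)c1OC | intermediate
10 | 5-iodo-1,3-dimethoxy-2-(3,4,5-trimethoxyphenoxy)benzene (fragment EF iodide) | COc1cc(Oc2c(OC)cc(I)cc2OC)cc(OC)c1OC | intermediate
11 | 5-bromo-2-[3,5-dimethoxy-4-(3,4,5-trimethoxyphenoxy)phenoxy]-1,3-dimethoxybenzene (fragment DEF bromide) | COc1cc(Oc2c(OC)cc(Oc3c(OC)cc(Br)cc3OC)cc2OC)cc(OC)c1OC | intermediate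
12 | 4-[3,5-dimethoxy-4-(3,4,5-trimethoxyphenoxy)phenoxy]-3,5-dimethoxyphenol (fragment DEF phenol) | Oc1cc(OC)c(Oc2cc(OC)c(Oc3cc(OC)c(OC)c(OC)c3)c(OC)c2)c(OC)c1 | intermediate
13 | methyl bromoacetate | COC(=O)CBr | starting material
14 | methyl 2-{4-[3,5-dimethoxy-4-(3,4,5-trimethoxyphenoxy)phenoxy]-3,5-dimethoxyphenoxy}acetate | COC(=O)COc1cc(OC)c(Oc2cc(OC)c(Oc3cc(OC)c(OC)c(OC)c3)c(OC)c2)c(OC)c1 | intermediate
15 | lithium 1-methoxy-3-[2,6-dimethoxy-4-(2,4,6-trimethoxyphenoxy)phenoxy]buta-1,3-dien-1-olate (dienolate of 7) | [Li+].[O-]C(OC)=CC(=C)Oc1c(OC)cc(Oc2c(OC)cc(OC)cc2OC)cc1OC | intermediate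
16 | methyl (E)-3-[2,6-dimethoxy-4-(2,4,6-trimethoxyphenoxy)phenoxy]-6-{4-[3,5-dimethoxy-4-(3,4,5-trimethoxyphenoxy)phenoxy]-3,5-dimethoxyphenoxy}-5-oxohex-2-enoate (present in the flask as its enolate) | COC(=O)/C=C(/Oc1c(OC)cc(Oc2c(OC)cc(OC)cc2OC)cc1OC)CC(=O)COc1cc(OC)c(Oc2cc(OC)c(Oc3cc(OC)c(OC)c(OC)c3)c(OC)c2)c(OC)c1 | intermediate
17 | 2-{4-[3,5-dimethoxy-4-(3,4,5-trimethoxyphenoxy)phenoxy]-3,5-dimethoxyphenoxy}-5-[2,6-dimethoxy-4-(2,4,6-trimethoxyphenoxy)phenoxy]benzene-1,3-diol (hexamer dodecamethyl ether) | COc1cc(OC)c(Oc2cc(OC)c(Oc3cc(O)c(Oc4cc(OC)c(Oc5cc(OC)c(Oc6cc(OC)c(OC)c(OC)c6)c(OC)c5)c(OC)c4)c(O)c3)c(OC)c2)c(OC)c1 | intermediate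
18 | CNP0187343.0 (hexameric phlorotannin, rings A to F joined C4–O–C1, fourteen free hydroxyls) | Oc1cc(O)c(Oc2cc(O)c(Oc3cc(O)c(Oc4cc(O)c(Oc5cc(O)c(Oc6cc(O)c(O)c(O)c6)c(O)c5)c(O)c4)c(O)c3)c(O)c2)c(O)c1 | target

**Summary**

Total step count: 11. Longest linear sequence: 7 steps (5, 6, 7, 8, 9, 10, 11).

Steps most likely to fail:

Step 10. Proton transfer from 14 to the dienolate may outrun acylation. Acylation may occur at the α-carbon. The chain may rest as the open keto ester or as the 2-pyranone because closure through the minor tautomer is too slow. Alkoxide may exchange with the aryloxy group at the enol ether carbon. The fallback does not build ring C but brings it in as a bought arene, using only the couplings already in the route. It sets out from 11 (and uses 1 and 5). Aromatic Finkelstein exchange (CuI, NaI, trans-N,N'-dimethylcyclohexane-1,2-diamine, dioxane, 110 °C) should give the iodide of fragment DEF F1. Iodide-selective Ullmann coupling of F1 with 1 (CuI, picolinic acid, K3PO4, DMSO, 80 °C) should give the bromide of fragment CDEF F2. Ullmann coupling of F2 with phenol 5 under the conditions of step 2 should give the hexamer tetradecamethyl ether F3. BBr3 as in step 11, with a larger excess, returns to the route at 18.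

Step 11. Cleavage of twelve methyl ethers may stop short and leave mixtures of partial ethers. The pyrogallol ring F and the other electron-rich rings may oxidise while the free polyphenol is chromatographed. The fallback sets out from 17 and changes the endgame to capture and release. After the BBr3 treatment the crude product is not isolated as such but peracetylated (Ac2O, pyridine, DMAP) to the tetradecaacetate of the hexamer F4, which is air-stable and separable on silica from under-cleaved material. Acid methanolysis (HCl in MeOH, argon, 40 °C) then releases 18.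

Step 7. Once the iodide is consumed, the C–Br bonds of 1 and of product 11 may enter the copper cycle and give oligomeric ethers. Residual bromide 9 in 10 would couple slowly. The fallback sets out from 10 and uses a halogen-free phenol whose formyl group is a latent hydroxyl. Ullmann coupling of 10 with syringaldehyde (4-hydroxy-3,5-dimethoxybenzaldehyde, COc1cc(C=O)cc(OC)c1O; CuI, picolinic acid, K3PO4, DMSO, 90 °C) should give the aldehyde of fragment DEF F5. Baeyer–Villiger oxidation (mCPBA, 3-chloroperbenzoic acid, CH2Cl2) should give the aryl formate of fragment DEF F6. Methanolysis (K2CO3, MeOH) returns to the route at 12, so that steps 7 and 8 are both replaced.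

**Further compounds**

F1 | step 10 | 5-iodo-2-[3,5-dimethoxy-4-(3,4,5-trimethoxyphenoxy)phenoxy]-1,3-dimethoxybenzene (iodide of fragment DEF) | COc1cc(Oc2c(OC)cc(Oc3c(OC)cc(I)cc3OC)cc2OC)cc(OC)c1OC
F2 | step 10 | 5-bromo-2-{4-[3,5-dimethoxy-4-(3,4,5-trimethoxyphenoxy)phenoxy]-3,5-dimethoxyphenoxy}-1,3-dimethoxybenzene (bromide of fragment CDEF) | COc1cc(Oc2c(OC)cc(Oc3c(OC)cc(Oc4c(OC)cc(Br)cc4OC)cc3OC)cc2OC)cc(OC)c1OC
F3 | step 10 | hexamer tetradecamethyl ether (all fourteen hydroxyls of 18 as methyl ethers) | COc1cc(OC)c(Oc2cc(OC)c(Oc3cc(OC)c(Oc4cc(OC)c(Oc5cc(OC)c(Oc6cc(OC)c(OC)c(OC)c6)c(OC)c5)c(OC)c4)c(OC)c3)c(OC)c2)c(OC)c1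
F4 | step 11 | tetradecaacetate of 18 | CC(=O)Oc1cc(OC(C)=O)c(Oc2cc(OC(C)=O)c(Oc3cc(OC(C)=O)c(Oc4cc(OC(C)=O)c(Oc5cc(OC(C)=O)c(Oc6cc(OC(C)=O)c(OC(C)=O)c(OC(C)=O)c6)c(OC(C)=O)c5)c(OC(C)=O)c4)c(OC(C)=O)c3)c(OC(C)=O)c2)c(OC(C)=O)c1
F5 | step 7 | 4-[3,5-dimethoxy-4-(3,4,5-trimethoxyphenoxy)phenoxy]-3,5-dimethoxybenzaldehyde | COc1cc(Oc2c(OC)cc(Oc3c(OC)cc(C=O)cc3OC)cc2OC)cc(OC)c1OC
F6 | step 7 | 4-[3,5-dimethoxy-4-(3,4,5-trimethoxyphenoxy)phenoxy]-3,5-dimethoxyphenyl formate | COc1cc(Oc2c(OC)cc(Oc3c(OC)cc(OC=O)cc3OC)cc2OC)cc(OC)c1OC
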